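**Retrosynthetic overview**

1. Labdane numbering is used: rings A and B are the decalin (C1–C10), ring C is the imide ring (C13, C14, C15, N, C16). Rings A and B with C5, C9 and C10 are bought as (+)-sclareolide; ring C is the only ring made, and it is made last.
2. Key disconnection: C14–C15 of ring C. C14 is the primary terminus of the allyl unit C12–C13–C14, whose central carbon C13 carries the acyl carbon C16, and C15 is the single carbon between C14 and N. An acyl isocyanate on C16 therefore holds an electrophilic, N–H-free C15 five atoms from an allylic C14–Br, and nickel-catalysed reduction joins these two electrophilic carbons (polarity reversal at C14).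
3. The isocyanate comes from aldehyde 10 by Morita–Baylis–Hillman addition of acrylamide (C12–C13), SN2′ bromination (fixes the 12,13 geometry) and oxalyl chloride (brings in C15).
4. Aldehyde 10 comes from sclareolide by C2–H chlorination, lactone opening to a Weinreb amide, dehydration to the 8(17)-alkene, allylic oxidation at C7, oxidation and Luche reduction to the 7β-alcohol, amide reduction and acetylation.

Key step: step 12

Assumption: N-tert-butyl-N-chloro-3,5-bis(trifluoromethyl)benzamide is taken as a purchasable reagent (otherwise it is one N-chlorination from the parent amide).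

**Route**

Step 1
Reactants: 1 (+)-sclareolide
Product: 2 2α-chlorosclareolide (equatorial chloride at labdane C2)
Conditions: N-tert-butyl-N-chloro-3,5-bis(trifluoromethyl)benzamide (1.2 equiv), Cs2CO3 (0.1 equiv), PhH, white LEDs, 55 °C
Reagents that add atoms: N-tert-butyl-N-chloro-3,5-bis(trifluoromethyl)benzamide, CC(C)(C)N(Cl)C(=O)c1cc(cc(c1)C(F)(F)F)C(F)(F)F
Why: Radical C–H chlorination with an N-chloroamide, in which the bulky amidyl radical should abstract hydrogen at C2 (the only ring A methylene not next to a quaternary carbon and remote from the deactivating lactone) and the C2 radical should take chlorine on the α face because the axial β direction is shielded by the axial methyl groups on C4 and C10, which sets the equatorial 2α chloride.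

Step 2
Reactants: 2 2α-chlorosclareolide
Product: 3 N-methoxy-N-methyl-2α-chloro-8α-hydroxy-13,14,15,16-tetranorlabdan-12-amide
Conditions: MeNH(OMe)·HCl (3 equiv), AlMe3 (3 equiv), CH2Cl2, 0 → 23 °C; aq potassium sodium tartrate
Reagents that add atoms: N,O-dimethylhydroxylamine hydrochloride, CNOC.Cl
Why: Weinreb amidation of the lactone by the aluminium amide cleaves the acyl C–O bond only, so the 8α oxygen and all ring stereocentres are untouched.

Step 3
Reactants: 3 N-methoxy-N-methyl-2α-chloro-8α-hydroxy-13,14,15,16-tetranorlabdan-12-amide
Product: 5 N-methoxy-N-methyl-2α-chloro-13,14,15,16-tetranorlabd-8(17)-en-12-amide, via the 8-O-chlorosulfite 4 (not isolated)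
Conditions: SOCl2, pyridine, CH2Cl2, −78 °C
Reagents that add atoms: none
Why: Dehydration of a tertiary alcohol through its chlorosulfite (E2 with pyridine), in which the equatorial 8α leaving group has no anti-periplanar ring hydrogen, so elimination should run mainly toward the C17 methyl group and give the exocyclic 8(17) alkene.

Step 4
Reactants: 5 N-methoxy-N-methyl-2α-chloro-13,14,15,16-tetranorlabd-8(17)-en-12-amide
Product: 6 N-methoxy-N-methyl-2α-chloro-7α-hydroxy-13,14,15,16-tetranorlabd-8(17)-en-12-amide
Conditions: SeO2 (0.5 equiv), tBuOOH, CH2Cl2, 23 °C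
Reagents that add atoms: tert-butyl hydroperoxide, CC(C)(C)OO (its oxygen is passed on by SeO2, O=[Se]=O)
Why: Selenium dioxide allylic oxidation (ene reaction at C17 followed by a [2,3]-sigmatropic shift) should return the double bond to C8–C17 and place oxygen on the ring methylene C7 and not on the hindered methine C9, expected on the α face, and the C7 configuration does not matter because step 5 removes it.

Step 5
Reactants: 6 N-methoxy-N-methyl-2α-chloro-7α-hydroxy-13,14,15,16-tetranorlabd-8(17)-en-12-amide
Product: 7 N-methoxy-N-methyl-2α-chloro-7-oxo-13,14,15,16-tetranorlabd-8(17)-en-12-amide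
Conditions: Dess–Martin periodinane, CH2Cl2, 0 → 23 °C
Reagents that add atoms: none
Why: Dess–Martin oxidation of the allylic alcohol should give the exocyclic enone under near-neutral conditions that leave C9 and the 8(17) alkene in place.

Step 6
Reactants: 7 N-methoxy-N-methyl-2α-chloro-7-oxo-13,14,15,16-tetranorlabd-8(17)-en-12-amide
Product: 8 N-methoxy-N-methyl-2α-chloro-7β-hydroxy-13,14,15,16-tetranorlabd-8(17)-en-12-amide
Conditions: NaBH4, CeCl3·7H2O, MeOH, −78 °C
Reagents that add atoms: none
Why: Luche reduction should deliver hydride 1,2 along the axial α trajectory at C7 (past only the axial hydrogens on C5 and C9), which sets C7 as the equatorial 7β alcohol while the Weinreb amide is not reduced.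

Step 7
Reactants: 8 N-methoxy-N-methyl-2α-chloro-7β-hydroxy-13,14,15,16-tetranorlabd-8(17)-en-12-amide
Product: 9 2α-chloro-7β-hydroxy-13,14,15,16-tetranorlabd-8(17)-en-12-al
Conditions: iBu2AlH (2.5 equiv), THF, −78 °C; aq potassium sodium tartrate
Reagents that add atoms: none
Why: Weinreb amide reduction, in which the first equivalent of hydride is used up by the 7-OH and the next forms the chelated tetrahedral aluminate that releases the aldehyde only on work-up, so over-reduction should not occur.

Step 8
Reactants: 9 2α-chloro-7β-hydroxy-13,14,15,16-tetranorlabd-8(17)-en-12-al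
Product: 10 7β-acetoxy-2α-chloro-13,14,15,16-tetranorlabd-8(17)-en-12-al
Conditions: Ac2O, pyridine, DMAP (cat.), CH2Cl2, 0 °C
Reagents that add atoms: acetic anhydride, CC(=O)OC(C)=O
Why: DMAP-catalysed acylation of the unhindered equatorial secondary alcohol should be fast at 0 °C, and the aldehyde has no stereocentre at its α carbon to lose.

Step 9
Reactants: 10 7β-acetoxy-2α-chloro-13,14,15,16-tetranorlabd-8(17)-en-12-al; 11 acrylamide
Product: 12 7β-acetoxy-2α-chloro-12-hydroxy-15-norlabda-8(17),13-dien-16-amide (both C12 epimers)
Conditions: acrylamide 11 (3 equiv), DABCO (1 equiv), 1,4-dioxane–H2O (1:1), 23 °C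
Reagents that add atoms: none
Why: Morita–Baylis–Hillman reaction, in which DABCO adds to acrylamide and the resulting enolate adds to the unhindered aldehyde to form the C12–C13 bond, and the new C12 carbinol centre is formed as a mixture that step 10 removes.

Step 10
Reactants: 12 7β-acetoxy-2α-chloro-12-hydroxy-15-norlabda-8(17),13-dien-16-amide
Product: 13 (12Z)-7β-acetoxy-14-bromo-2α-chloro-15-norlabda-8(17),12-dien-16-amide
Conditions: NBS, Me2S, CH2Cl2, −20 → 0 °C (reagent formed first, then 12 added)
Reagents that add atoms: N-bromosuccinimide, O=C1CCC(=O)N1Br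
Why: Corey–Kim-type activation of the allylic hydroxyl followed by SN2′ attack of bromide at C14 should give the rearranged primary bromide, with the 12Z geometry (C11 trans to the carboxamide) following from minimised allylic strain, as for Morita–Baylis–Hillman adducts of acrylates.

Step 11
Reactants: 13 (12Z)-7β-acetoxy-14-bromo-2α-chloro-15-norlabda-8(17),12-dien-16-amide
Product: 15 (12Z)-7β-acetoxy-14-bromo-2α-chloro-15-norlabda-8(17),12-dien-16-oyl isocyanate, via the N-chlorooxalyl amide 14 (not isolated)
Conditions: (COCl)2 (1.3 equiv), ClCH2CH2Cl, 0 → 70 °C, N2 sweep; concentrate, use crude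
Reagents that add atoms: oxalyl chloride, O=C(Cl)C(=O)Cl
Why: Conversion of a primary carboxamide into an acyl isocyanate with oxalyl chloride, in which N-acylation gives the chlorooxalyl amide that loses HCl and CO on warming, is standard for 2-substituted acrylamides and should leave the allylic bromide and the alkene geometry alone.

Step 12
Reactants: 15 (12Z)-7β-acetoxy-14-bromo-2α-chloro-15-norlabda-8(17),12-dien-16-oyl isocyanate
Product: 16 (12E)-7β-acetoxy-2α-chlorolabda-8(17),12-diene-15,16-dicarboximide (the target)
Conditions: NiBr2(MeOCH2CH2OMe) (10 mol %), 4,4′-di-tert-butyl-2,2′-bipyridine (12 mol %), Mn powder (3 equiv), THF (0.01 M, slow addition of 15), 0 → 23 °C; then aq NH4Cl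
Reagents that add atoms: none
Why: Proposed new method: zerovalent nickel, made in the flask from NiBr2 and Mn, should add oxidatively to the primary allylic C14–Br bond of 15 to give a 2-acyl allylnickel bromide, whose σ-bound C14 then adds to the sp-hybridised C15 of the acyl isocyanate held five atoms away, and Mn reduces the resulting divalent nickel imidate back to zerovalent nickel, so that two electrophilic carbons are joined reductively; aqueous NH4Cl then protonates the imidate nitrogen. The closest known reaction types are the nickel-catalysed reductive amidation of alkyl bromides with isocyanates, the nickel-catalysed reductive carboxylation of allyl esters with CO2 and the addition of 2-alkoxycarbonylallylnickel bromides to carbonyl groups; new here are the acyl isocyanate, the allylic bromide and the intramolecular setting. Ring C closes in a 5-exo-dig mode with respect to the C15=O π bond (nucleophile C14, chain C13–C16–N), a geometry that an η1-allyl bound at C14 reaches without strain, whereas bond formation at C12 from that species would need the C12–C13 π bond to attack endo. No stereocentre is formed; the 12E geometry of 16 is the 12Z geometry of the bromide (C11 cis to C14 in both) carried through the allylnickel. The step needs C14 over C12 regioselectivity, secured by the unhindered primary terminus and by conjugation of the product alkene with C16, and chemoselectivity for the allylic bromide over the 7β-acetate and the 2α-chloride, secured by the fast oxidative addition of the activated bromide, by the equatorial C7–O bond lying near the nodal plane of the C8–C17 π bond (poor overlap for ionisation) and by the inertness of an unactivated secondary chloride at 23 °C. High dilution with slow addition of 15 should suppress allyl–allyl dimerisation, and an amide-free solvent is chosen because acyl isocyanates react with DMF.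

**Compound list**

1 | (+)-sclareolide, (3aR,5aS,9aS,9bR)-3a,6,6,9a-tetramethyldecahydronaphtho[2,1-b]furan-2(1H)-one | C[C@@]12CC[C@H]3C(C)(C)CCC[C@]3(C)[C@H]1CC(=O)O2 | starting material
2 | 2α-chlorosclareolide | C[C@@]12CC[C@H]3C(C)(C)C[C@H](Cl)C[C@]3(C)[C@H]1CC(=O)O2 | intermediate
3 | N-methoxy-N-methyl-2α-chloro-8α-hydroxy-13,14,15,16-tetranorlabdan-12-amide | C[C@@]1(O)CC[C@H]2C(C)(C)C[C@H](Cl)C[C@]2(C)[C@H]1CC(=O)N(C)OC | intermediate
4 | 8-O-chlorosulfite of 3 (not isolated) | C[C@@]1(OS(Cl)=O)CC[C@H]2C(C)(C)C[C@H](Cl)C[C@]2(C)[C@H]1CC(=O)N(C)OC | intermediate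
5 | N-methoxy-N-methyl-2α-chloro-13,14,15,16-tetranorlabd-8(17)-en-12-amide | C=C1CC[C@H]2C(C)(C)C[C@H](Cl)C[C@]2(C)[C@H]1CC(=O)N(C)OC | intermediate
6 | N-methoxy-N-methyl-2α-chloro-7α-hydroxy-13,14,15,16-tetranorlabd-8(17)-en-12-amide | C=C1[C@H](O)C[C@H]2C(C)(C)C[C@H](Cl)C[C@]2(C)[C@H]1CC(=O)N(C)OC | intermediate
7 | N-methoxy-N-methyl-2α-chloro-7-oxo-13,14,15,16-tetranorlabd-8(17)-en-12-amide | C=C1C(=O)C[C@H]2C(C)(C)C[C@H](Cl)C[C@]2(C)[C@H]1CC(=O)N(C)OC | intermediate
8 | N-methoxy-N-methyl-2α-chloro-7β-hydroxy-13,14,15,16-tetranorlabd-8(17)-en-12-amide | C=C1[C@@H](O)C[C@H]2C(C)(C)C[C@H](Cl)C[C@]2(C)[C@H]1CC(=O)N(C)OC | intermediate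
9 | 2α-chloro-7β-hydroxy-13,14,15,16-tetranorlabd-8(17)-en-12-al | C=C1[C@@H](O)C[C@H]2C(C)(C)C[C@H](Cl)C[C@]2(C)[C@H]1CC=O | intermediate
10 | 7β-acetoxy-2α-chloro-13,14,15,16-tetranorlabd-8(17)-en-12-al | C=C1[C@@H](OC(C)=O)C[C@H]2C(C)(C)C[C@H](Cl)C[C@]2(C)[C@H]1CC=O | intermediate
11 | acrylamide | C=CC(N)=O | starting material
12 | 7β-acetoxy-2α-chloro-12-hydroxy-15-norlabda-8(17),13-dien-16-amide (C12 epimer mixture, centre removed in step 10) | C=C1[C@@H](OC(C)=O)C[C@H]2C(C)(C)C[C@H](Cl)C[C@]2(C)[C@H]1CC(O)C(=C)C(N)=O | intermediate
13 | (12Z)-7β-acetoxy-14-bromo-2α-chloro-15-norlabda-8(17),12-dien-16-amide | C=C1[C@@H](OC(C)=O)C[C@H]2C(C)(C)C[C@H](Cl)C[C@]2(C)[C@H]1C/C=C(\CBr)C(N)=O | intermediate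
14 | N-chlorooxalyl derivative of 13 (not isolated) | C=C1[C@@H](OC(C)=O)C[C@H]2C(C)(C)C[C@H](Cl)C[C@]2(C)[C@H]1C/C=C(\CBr)C(=O)NC(=O)C(Cl)=O | intermediate
15 | (12Z)-7β-acetoxy-14-bromo-2α-chloro-15-norlabda-8(17),12-dien-16-oyl isocyanate | C=C1[C@@H](OC(C)=O)C[C@H]2C(C)(C)C[C@H](Cl)C[C@]2(C)[C@H]1C/C=C(\CBr)C(=O)N=C=O | intermediate
16 | (12E)-7β-acetoxy-2α-chlorolabda-8(17),12-diene-15,16-dicarboximide, an (E)-3-alkylidenepyrrolidine-2,5-dione | C=C1[C@@H](OC(C)=O)C[C@H]2C(C)(C)C[C@H](Cl)C[C@]2(C)[C@H]1C/C=C1\CC(=O)NC1=O | target

**Step count and risks**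

Total step count: 12. Longest linear sequence: 12 steps, from (+)-sclareolide 1.

Steps most likely to fail:

Step 12 (the new nickel-catalysed ring closure). What may go wrong: reductive allyl–allyl dimerisation or plain reduction of the C14–Br bond, bond formation at C12 in place of C14, and nickel-induced oligomerisation of the isocyanate. The fallback uses known chemistry and sets out from aldehyde 10. Wittig olefination in THF at reflux with the stabilised ylide 3-(triphenylphosphoranylidene)pyrrolidine-2,5-dione F1, made from maleimide and PPh3 in acetone, should give the E-alkylidene succinimide directly and comes back to the route at target 16. Steps 9 to 12 are then not needed, and ring C is brought in with maleimide and not closed at C14–C15.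

Step 11. What may go wrong: the HCl released may add to or isomerise the 8(17) alkene, ionise the allylic acetate, or the chlorooxalyl amide may fragment incompletely. The fallback sets out from bromo amide 13. Silylation with N,O-bis(trimethylsilyl)acetamide (no amine base, which would quaternise the allylic bromide) should give the N,O-bis(trimethylsilyl) imidate F2. After removal of volatiles, phosgene in toluene at 0 °C should release Me3SiCl in place of HCl, and the sequence comes back at isocyanate 15.

Step 9. What may go wrong: slow addition to an enolisable aliphatic aldehyde, competing aldol self-condensation, and saponification of the 7-acetate in the aqueous amine medium. The fallback sets out from aldehyde 10. A water-free Morita–Baylis–Hillman reaction with neat acrylonitrile and DABCO should give the hydroxy nitrile 7β-acetoxy-2α-chloro-12-hydroxy-15-norlabda-8(17),13-diene-16-nitrile F3. Neutral platinum-catalysed hydration of the nitrile (PtH(PMe2OH)(PMe2O)2H, aq EtOH, 80 °C) then comes back at hydroxy amide 12.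

**Further compounds**

F1 | step 12 | 3-(triphenylphosphoranylidene)pyrrolidine-2,5-dione | O=C1CC(=P(c2ccccc2)(c2ccccc2)c2ccccc2)C(=O)N1
F2 | step 11 | trimethylsilyl (12Z)-7β-acetoxy-14-bromo-2α-chloro-N-(trimethylsilyl)-15-norlabda-8(17),12-dien-16-imidate | C=C1[C@@H](OC(C)=O)C[C@H]2C(C)(C)C[C@H](Cl)C[C@]2(C)[C@H]1C/C=C(\CBr)C(O[Si](C)(C)C)=N[Si](C)(C)C
F3 | step 9 | 7β-acetoxy-2α-chloro-12-hydroxy-15-norlabda-8(17),13-diene-16-nitrile (C12 epimer mixture) | C=C1[C@@H](OC(C)=O)C[C@H]2C(C)(C)C[C@H](Cl)C[C@]2(C)[C@H]1CC(O)C(=C)C#N
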